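The theta run flattens at 41.5 % of intermediate by 60.0 min. The zeta run, with half the partner, reads 48.7 % at 50.0 min, higher than the theta top, so I take it that partner pulls intermediate away.

| flask | starting material | partner | remark | time |
|---|---|---|---|---|
| theta | 0.10 M | 1.3 equiv | run made earlier |  |
| gamma | 0.050 M | 1.3 equiv | run made earlier |  |
| eta | 0.20 M | 1.3 equiv | run made earlier |  |
| zeta | 0.10 M | 0.65 equiv | run made earlier |  |
| noon | 0.10 M | 1.30 equiv (fed, over 1.00 h) | a stirred flask in which partner is dosed at a steady rate over 1.00 h without added volume, worked up at 1.0 h | 1.0 h |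
| dusk | 0.10 M | 1.30 equiv | everything together in a closed stirred flask, run for 1.0 h | 1.0 h |
| autumn | 0.10 M (fed, over 1.00 h) | 1.30 equiv | a stirred flask in which starting material is dosed at a steady rate over 1.00 h without added volume, worked up at 1.0 h | 1.0 h |
| dawn | 0.10 M | 1.30 equiv | a single well-mixed tank run continuously and read at steady state, 1.0 h in it on average |  |

| run | time / min | intermediate / % | target / % |
|---|---|---|---|
| theta | 5.00 | 10.3 | 0 |
| theta | 8.00 | 15.3 | 1.0 |
| theta | 12.0 | 21.5 | 1.2 |
| theta | 15.0 | 23.5 | 2.4 |
| theta | 25.0 | 33.4 | 2.9 |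
| theta | 40.0 | 40.2 | 7.1 |
| theta | 60.0 | 41.5 | 11.5 |
| gamma | 6.00 | 12.5 | 0 |
| gamma | 15.0 | 25.5 | 0 |
| gamma | 20.0 | 32.5 | 0 |
| gamma | 30.0 | 39.8 | 3.5 |
| gamma | 40.0 | 48.9 | 4.7 |
| gamma | 50.0 | 50.1 | 10.0 |
| eta | 6.00 | 12.8 | 1.4 |
| eta | 15.0 | 21.4 | 2.0 |
| eta | 20.0 | 25.1 | 3.4 |
| eta | 30.0 | 30.3 | 5.1 |
| eta | 40.0 | 29.6 | 7.4 |
| eta | 50.0 | 28.3 | 11.2 |
| zeta | 4.00 | 7.4 | 0 |
| zeta | 12.0 | 22.5 | 2.5 |
| zeta | 20.0 | 32.5 | 2.3 |
| zeta | 30.0 | 41.3 | 3.4 |
| zeta | 50.0 | 48.7 | 4.3 |

(scatter of a reading: 1 percentage point)

- the stated concentrations are those of everything mixed, before any reaction; amounts are the same in each set-up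
- the earlier runs were read with a standard deviation of 1 percentage point
- the feed brings no volume worth counting
- the earlier runs were made in a closed, stirred flask

1. the set-up with the highest amount of intermediate at the outlet or at the end, in percent of the starting material put in ("none" if the first two lie within 2 percentage points) (noon / dusk / autumn / dawn / none)
2. amount of intermediate at the outlet or at the end, in percent of the starting material put in, noon
3. amount of intermediate at the outlet or at the end, in percent of the starting material put in, dusk
4. amount of intermediate at the outlet or at the end, in percent of the starting material put in, autumn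
5. amount of intermediate at the outlet or at the end, in percent of the starting material put in, dawn

Theta's first reading gives a forming constant of 1.24 h⁻¹, so I expect 29.1 % of the starting material left at 60.0 min, the last reading, which I take as the top of theta's curve. At a top, forming equals leaving. That gives 0.865 h⁻¹ for the exit constant, the pseudo-first-order share of intermediate leaving per hour at theta's [partner], which I take as the full charge and scale with the share of that charge present.

In noon, halfway through the feed, half of the partner charge has gone in. With theta's 33.4 % at 25.0 min as a stand-in for the intermediate, I reckon leaving at 0.145 h⁻¹ against forming at 0.666 h⁻¹, both as fractions of the charge, so I expect noon to be still climbing then. I therefore put dusk, a repeat of theta, at that top and noon above it.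

The forecast gives noon 43.5 %, dusk 41 %, autumn 33 % and dawn 29 %: “Noon is best, narrowly.”

The flasks give noon 48.7 %, dusk 39.7 %, autumn 30.9 % and dawn 26.3 %, so noon is best, 5.2 percentage points above the forecast.

    starting material → intermediate (k = 3.70 × 10⁻⁴ s⁻¹)
    partner + intermediate → target (k = 0.00180 L mol⁻¹ s⁻¹)
    starting material + target → side product (k = 0.0200 L mol⁻¹ s⁻¹)
    starting material ⇌ dormant form (K = 4.70, k = 6.20 × 10⁻⁵ s⁻¹)

At 1.0 h, noon holds 48.7 % of intermediate, 17.0 % of starting material and 86.9 % of its partner charge. With the exit constant 0.865 h⁻¹ scaled to that partner, leaving is 0.366 h⁻¹ and forming 0.210 h⁻¹, so leaving is ahead by 0.156 h⁻¹. The neighbour is the same noon flask read at 1.5 h. Held constant over the extra time, that fall takes off 7.8 points and points to 40.9 %. That neighbour flask holds 39.9 % of intermediate.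

Readings and results are calculated with constants of no real substance.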